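The decision is how to bring in the starting material: all at once, fed evenly, through a tank or through a tube.

all flasks: protic impurity 5.00 mM; free catalyst 1 mol%

|  | starting material | time | remark |
|---|---|---|---|
| summer | 0.25 M | 15 min | a closed flask charged with all of it at once and left for 15 min |
| dusk | 0.25 M (fed, over 15.0 min) | 15 min | all but starting material at the start; starting material goes in evenly over 15.0 min, the run ends at 15 min |
| midnight | 0.25 M |  | a single well-mixed tank run continuously and read at steady state, 15 min in it on average |
| dawn | 0.25 M | 15 min | plug flow through a tube for 15 min, no back-mixing |

    starting material + protic impurity → quenched substrate (k1 = 23 L mol⁻¹ min⁻¹)
    starting material + free catalyst → catalyst intermediate (k2 = 140 L mol⁻¹ min⁻¹)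
    catalyst intermediate → free catalyst + target (k3 = 990 min⁻¹)
    target → over-reaction product (k4 = 0.10 min⁻¹)

- the stated concentrations are those of everything mixed, before any reaction; amounts are the same in each set-up
- the feed brings no volume worth counting
- run time (summer): 15 min

- the set-up with the highest amount of target at the outlet or at the end, in percent of the starting material put in ("none" if the first two lie within 2 percentage points) (summer / dusk / midnight / dawn / none)
- amount of target at the outlet or at the end, in percent of the starting material put in, summer
- amount of target at the outlet or at the end, in percent of the starting material put in, dusk
- amount of target at the outlet or at the end, in percent of the starting material put in, midnight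
- amount of target at the outlet or at the end, in percent of the starting material put in, dawn

The catalyst intermediate falls apart at 990 min⁻¹, while free catalyst is captured at no more than 35.0 min⁻¹, so no more than 3.41 % of the catalyst sits as catalyst intermediate and the starting material is consumed as a pseudo-first-order reactant. The capture constant times the catalyst charged gives 0.350 min⁻¹, the catalyst pull: the fraction of the starting material present that is consumed per minute. The pull exceeds the loss of target, 0.10 min⁻¹, so a charge made at once is consumed early and the target then decays through the rest of the 15 min. With the protic impurity taking 2.00 % of the charge, summer and dawn, which run the same course in time, reckon to 29.9 %, and midnight reckons to 32.9 %.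

In dusk the inflow meets the pull, so the starting material climbs towards 0.0476 M and ends at 18.9 % of the charge. The same balance carried on to the target gives 45.1 %. A neighbour flask looks nearly the same as dusk but holds 0.4 mol% of free catalyst. Its pull is 0.140 min⁻¹, less than the 0.350 min⁻¹ of dusk, so the same feed should leave 41.8 % unconsumed and reach 34.3 % of target.

The forecast gives 30.1 % for summer, 45.2 % for dusk, 32.9 % for midnight and 30.1 % for dawn, and names dusk, in its words “target formed late has had less time to degrade”, with figures for summer, dusk and dawn that are not those of this reckoning.

The simulation gives 30.0 % for summer, 45.2 % for dusk, 32.9 % for midnight and 30.0 % for dawn, so the best is dusk. In dusk the half-life of starting material by capture at the end is 2.0 min, against 1.98 min from the pull, and it is shorter than the target's half-life of 6.9 min. Dusk's starting material peaks at 0.0476 M and ends at 19.0 % of the charge, with target at 45.2 %. The neighbour flask, with its pull of 0.140 min⁻¹, ends with 41.8 % of the charge as starting material and 34.0 % as target.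

(The constants come from no measurement; the run is a simulation.)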